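## Analysis of the target

The target is a cembranoid, numbered here in the cembrane way: C1–C14 form the 14-membered carbocycle, C15 (with methyl C17) and the carbonyl C16 close a six-membered lactone from C1 to the oxygen on C3, C18 is the methyl on C4, C19 the exocyclic methylene on C8 and C20 the methyl on C12. The lactone shares the C1–C2–C3 segment with the large ring, so the molecule is a bridged bicycle. There are seven stereocentres: 1R, 3R, 4S, 7S, 11S, 12S and 15S. On the lactone the C14 and C4 branches are cis and the C17 methyl is trans to C14, so all three substituents can be equatorial; C3/C4 form an erythro diol pattern. C7 and the trans C11/C12 epoxide are remote from the lactone and from each other, so no centre can be relied on to relay its configuration across the ring. The sensitive groups are the trisubstituted epoxide (acid-labile and open to transannular attack by the C4 or C7 hydroxyl), the allylic alcohol next to the C8 methylene, the base-epimerisable C15 and the tertiary C4 alcohol. The difficulties are closing a 14-membered ring without creating a geometric or stereochemical ambiguity, and placing oxygen on C7 and not on C6. The strategy rests on two facts: C7 is a carbinol between the C6 methylene and the methylene-bearing C8, which is the reduced, hydrated form of a C6≡C7–C8(=C19) enyne; and the C4 hydroxyl lies three bonds from C6, so it can reach C7 through a five-membered ring and only C7.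

## Retrosynthetic reasoning

The epoxide is removed first (35 to 34). It is the most fragile group and would not survive the acid, fluoride and Lewis-acid steps that precede it; the forward step must epoxidise the trisubstituted C11=C12 olefin in the presence of the allylic 1,1-disubstituted C8=C19 olefin, with reagent control of the face.

The C7–H bond is cut next (34 to enone 33), and the C7 carbonyl oxygen is then traced to an alkyne (33 to 31 through the cyclic enol ether 32). An alkyne hydration normally has no regiocontrol, but here the free C4 hydroxyl of 31 can only add in a 5-endo sense, which puts oxygen on C7. The silyl ether 30 is the protected form of 31.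

The C6≡C7 bond of 30 is the ring-closing disconnection and leads to the diyne 29 with two methyl-capped alkynes. It is cut there because a triple bond has no geometry, because alkyne metathesis leaves both olefins alone, and because the bond sits exactly where the later oxygenation needs it. The forward step has to favour ring closure over oligomerisation.

Diyne 29 is cut at the C10–C11 sp3–sp2 bond into the vinyl iodide 23 and the alkyl iodide 27 (used as its zinc reagent 28). This keeps the C11=C12 geometry a property of 23, fixed before any ring exists, and joins two fragments of unequal size late.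

Iodide 27 comes from alcohol 26, which is the coupling product of 3-bromo-3-buten-1-ol 24 and propyne 25; the C7–C8 bond of the enyne is therefore bought from a commercial 2-bromoalkene.

The lactone of 23 is opened at the C16–O bond: 23 comes from its C15 epimer mixture 22, that from hydroxy lactone 21 and that from triol 18 by oxidation of the primary C16 alcohol. C15 is not controlled when it is made; it is set by equilibration once the lactone ring exists, where the all-equatorial arrangement should be the stable one.

The C5–C6 bond of 17/18 is cut to a propynyl anion and the terminal epoxide 16. Epoxide 16 comes from allylic alcohol 15 by hydroxyl-directed epoxidation, which sets C4 from C3, and 15 comes from enone 14 by reagent-controlled reduction, which sets C3. The tertiary C4 carbinol is thereby made from an olefin face and not by addition to a ketone.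

Enone 14 is the oxidised form of 13, whose vinyl iodide is the syn-carbometalation product of the terminal alkyne in 11. The C3–C4 bond of 11 is cut to aldehyde 10 and an isopropenyl nucleophile. Alkyne 9, the acetal of 10, comes from methyl ketone 7. The ketone carbon becomes C12 and its methyl becomes C11, so the (E)-olefin is built with the C20 methyl delivered syn to the metal.

Keto acetal 7 is the product of cleaving the cyclohexene of 4, and 4 (via 3) is (R)-limonene 1 after hydroboration of the isopropenyl group and silylation. Limonene supplies C1 in the correct absolute configuration together with C2, C3, C12–C17.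

## Alternatives that were turned down

Alternative 1: The lactone C3–O bond is disconnected. In the forward step the C16 carboxylate of the macrocyclic bis-epoxy acid A2 would open the (3S,4S)-epoxide at C3 with inversion, giving the lactone and the free C4 hydroxyl of A1 (the 7-O-triethylsilyl ether of the target) while the 11,12-epoxide stays. In its favour, it creates C3 and C4 stereospecifically in one step from an (E)-olefin epoxide, mirrors a plausible biosynthesis, and ends one deprotection from the target; on late-stage step economy it is stronger than the chosen route. Against it, A2 needs the complete 14-membered ring with two trisubstituted epoxides, each installed face-selectively on a flexible macrocycle and chemoselectively beside the C8 methylene. The carboxylate must then choose 6-exo attack at C3 over 7-endo attack at the tertiary C4 (which acid activation favours) and must not touch the second epoxide, which the C7 oxygen or the acid itself can reach across the ring. C15 has no ring to equilibrate in before the last step, and the macrocyclisation is not solved, only postponed. The chosen route gives up the one-step C3/C4 installation but sets both centres on an open-chain allylic alcohol, where directed epoxidation is predictable, and has the lactone in place to stiffen the ring-closure precursor.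

Alternative 2: The C11=C12 double bond is disconnected. Low-valent titanium would couple the C11 aldehyde and the C12 methyl ketone of keto aldehyde A4 reductively, closing the ring and forming the olefin of A3 in one step. This is a classical cembranoid ring closure and is shorter at the macrocyclisation stage than the chosen route, and the limonene-derived methyl ketone would be used as it is. Against it, an aldehyde–ketone coupling gives a trisubstituted olefin whose E/Z ratio is set only by ring strain. The lactone cannot survive the reductant and must be carried as the lactol methyl acetal (extra redox steps). The allylic C7 silyl ether and the free tertiary alcohol are exposed to an oxophilic reductant used in large excess. The chosen route fixes the C11=C12 geometry by syn-carbometalation before the ring exists and closes the ring at a bond that has no geometry.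

Alternative 3: C1 is made the linchpin and the C1–C14 and C1–C2 bonds are disconnected. Lithiated 1,3-dithiane A7 would be alkylated by the C14 iodide of iodo epoxide A6 and, after a second lithiation, would open the C2–C3 epoxide at C2 to give the macrocyclic dithiane A5 with a free C3 hydroxyl. It is the most convergent and modular of the four plans, and C3 comes cleanly from an epoxide. Against it, the first alkylation must distinguish an iodide from an epoxide in the same molecule, and the ring closure is an intramolecular attack of a hindered 2-alkyl dithiane anion. Above all, A5 carries C1 as a masked ketone, whereas the target needs a C1–H stereocentre bearing the C15 propionate branch. That means unmasking, attaching C15–C17, and setting C1 and C15 on the finished macrocycle, where facial control is the least predictable. The chosen route takes C1 from the chiral pool and settles C15 before ring closure, at the price of a longer linear sequence.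

Key step: step 19

Assumption: of the two C15 epimers of lactone 22, the one with the C17 methyl equatorial and trans to the C14 chain (15S) is taken to be the more stable, so that base equilibration converges on 23.

## Route

Step 1
Reactants: 1 (R)-(+)-limonene
Product: 3 2-[(1R)-4-methylcyclohex-3-en-1-yl]propan-1-ol (both epimers at the new centre, the later C15), via B-alkyl-9-borabicyclononane adduct 2 (not isolated)
Conditions: 9-BBN, THF, 0 °C→rt; then NaOH, H2O2, 0 °C
Reagents that add atoms: hydrogen peroxide, OO
Why: Hydroboration–oxidation; 9-BBN should take the 1,1-disubstituted exocyclic olefin much faster than the trisubstituted ring olefin and place boron on the terminal carbon. The new centre forms without control and both epimers are carried on deliberately, because C15 is corrected by equilibration in step 15.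

Step 2
Reactants: 3 2-[(1R)-4-methylcyclohex-3-en-1-yl]propan-1-ol
Product: 4 tert-butyl{2-[(1R)-4-methylcyclohex-3-en-1-yl]propoxy}diphenylsilane (C15 epimers)
Conditions: t-BuPh2SiCl, imidazole, CH2Cl2, rt
Reagents that add atoms: tert-butyl(chloro)diphenylsilane, CC(C)(C)[Si](Cl)(c1ccccc1)c1ccccc1
Why: Standard silylation of a primary alcohol; the tert-butyldiphenylsilyl group is chosen because it should survive the acid of steps 3 and 5 and the organometallic steps up to step 11.

Step 3
Reactants: 4 tert-butyl{2-[(1R)-4-methylcyclohex-3-en-1-yl]propoxy}diphenylsilane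
Product: 7 (5R)-7-{[tert-butyl(diphenyl)silyl]oxy}-5-(2,2-dimethoxyethyl)-6-methylheptan-2-one (C15 epimers), via methoxy hydroperoxide aldehyde 5 (not isolated), via hydroperoxy acetal 6 (not isolated)
Conditions: O3, CH2Cl2/MeOH, −78 °C; p-TsOH (cat.), rt; then NaHCO3, Me2S, rt
Reagents that add atoms: ozone, [O-][O+]=O; methanol, CO
Why: Unsymmetrical ozonolysis of a cycloalkene: methanol traps the carbonyl oxide at the more substituted terminus (C12) as a methoxy hydroperoxide and leaves the C3 aldehyde, which the acid converts to its dimethyl acetal before the sulfide reduces the hydroperoxide to the methyl ketone. The only olefin left in 4 is the ring olefin, so no chemoselectivity is asked of ozone.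

Step 4
Reactants: 7 (5R)-7-{[tert-butyl(diphenyl)silyl]oxy}-5-(2,2-dimethoxyethyl)-6-methylheptan-2-one
Product: 9 tert-butyl{[(3R)-3-(2,2-dimethoxyethyl)-2-methylhept-6-yn-1-yl]oxy}diphenylsilane (C15 epimers), via enol phosphate 8 (not isolated)
Conditions: LiN(i-Pr)2, THF, −78 °C; ClP(O)(OEt)2, −78 °C→rt; then LiN(i-Pr)2 (2.3 equiv), −78 °C→rt
Reagents that add atoms: none
Why: Negishi conversion of a methyl ketone into a terminal alkyne: kinetic deprotonation on the methyl side, O-phosphorylation and base-induced elimination of the terminal enol phosphate. The ketone carbon becomes C12 and the former methyl carbon becomes the alkyne CH, the later C11; acetal and silyl ether are inert to the amide base.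

Step 5
Reactants: 9 tert-butyl{[(3R)-3-(2,2-dimethoxyethyl)-2-methylhept-6-yn-1-yl]oxy}diphenylsilane
Product: 10 (3R)-3-{1-[tert-butyl(diphenyl)silyl]oxypropan-2-yl}hept-6-ynal (C15 epimers)
Conditions: PPTS, acetone/H2O, 50 °C
Reagents that add atoms: water, O
Why: Mild acid hydrolysis of a dimethyl acetal; the silyl ether and the alkyne should be untouched, and C1 is β to the aldehyde and cannot epimerise. The acetal is removed here because it would not tolerate the trialkylaluminium of step 7.

Step 6
Reactants: 10 (3R)-3-{1-[tert-butyl(diphenyl)silyl]oxypropan-2-yl}hept-6-ynal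
Product: 11 (5R)-5-{1-[tert-butyl(diphenyl)silyl]oxypropan-2-yl}-2-methylnon-1-en-8-yn-3-ol (epimers at C3 and C15)
Conditions: CH2=C(CH3)MgBr, THF, −78 °C
Reagents that add atoms: isopropenylmagnesium bromide, CC(=C)[Mg]Br
Why: Grignard 1,2-addition to an aldehyde, which at −78 °C should be much faster than deprotonation of the terminal alkyne. The C3 configuration is not controlled and need not be, since C3 is oxidised in step 8 and set in step 9.

Step 7
Reactants: 11 (5R)-5-{1-[tert-butyl(diphenyl)silyl]oxypropan-2-yl}-2-methylnon-1-en-8-yn-3-ol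
Product: 13 (5R,8E)-5-{1-[tert-butyl(diphenyl)silyl]oxypropan-2-yl}-9-iodo-2,8-dimethylnona-1,8-dien-3-ol (epimers at C3 and C15), via alkenylalane 12 (not isolated)
Conditions: AlMe3, Cp2ZrCl2 (cat.), CH2Cl2, 0 °C→rt; then I2, THF, −30→0 °C
Reagents that add atoms: trimethylaluminium, C[Al](C)C; iodine, II
Why: Zirconium-catalysed carboalumination of a terminal alkyne (Negishi) adds methyl (C20) to C12 and aluminium to C11 in a syn sense, and iodinolysis with retention should give the (E)-vinyl iodide only. The hydroxyl is carried as its aluminium alkoxide and the 1,1-disubstituted olefin does not carbometalate under these conditions.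

Step 8
Reactants: 13 (5R,8E)-5-{1-[tert-butyl(diphenyl)silyl]oxypropan-2-yl}-9-iodo-2,8-dimethylnona-1,8-dien-3-ol
Product: 14 (5R,8E)-5-{1-[tert-butyl(diphenyl)silyl]oxypropan-2-yl}-9-iodo-2,8-dimethylnona-1,8-dien-3-one (C15 epimers)
Conditions: Dess–Martin periodinane, NaHCO3, CH2Cl2, 0 °C→rt
Reagents that add atoms: none
Why: Dess–Martin oxidation of a secondary allylic alcohol under buffered, non-acidic conditions, which removes the C3 mixture and should not isomerise the isopropenyl ketone.

Step 9
Reactants: 14 (5R,8E)-5-{1-[tert-butyl(diphenyl)silyl]oxypropan-2-yl}-9-iodo-2,8-dimethylnona-1,8-dien-3-one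
Product: 15 (3R,5R,8E)-5-{1-[tert-butyl(diphenyl)silyl]oxypropan-2-yl}-9-iodo-2,8-dimethylnona-1,8-dien-3-ol (C15 epimers)
Conditions: (S)-2-methyl-CBS-oxazaborolidine (cat.), catecholborane, toluene, −78 °C
Reagents that add atoms: none
Why: Corey–Bakshi–Shibata reduction of an enone; the α-methylvinyl group acts as the large substituent and the C2 methylene as the small one, so the (S)-catalyst should deliver hydride to give the (3R)-alcohol. Catecholborane at −78 °C should leave the vinyl iodide and the olefin alone.

Step 10
Reactants: 15 (3R,5R,8E)-5-{1-[tert-butyl(diphenyl)silyl]oxypropan-2-yl}-9-iodo-2,8-dimethylnona-1,8-dien-3-ol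
Product: 16 (1R,3R,6E)-3-{1-[tert-butyl(diphenyl)silyl]oxypropan-2-yl}-7-iodo-6-methyl-1-[(2S)-2-methyloxiran-2-yl]hept-6-en-1-ol (C15 epimers)
Conditions: VO(acac)2 (cat.), t-BuOOH, CH2Cl2, 0 °C→rt
Reagents that add atoms: tert-butyl hydroperoxide, CC(C)(C)OO
Why: Vanadium-catalysed hydroxyl-directed epoxidation of an allylic alcohol. The methyl on the olefin carbon next to the carbinol forces the carbinol hydrogen, not the chain, to eclipse it in the transition state, so oxygen should be delivered to the face that gives the erythro epoxy alcohol, which is (4S) from the (3R)-alcohol. The vinyl iodide olefin has no directing group and should not react.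

Step 11
Reactants: 16 (1R,3R,6E)-3-{1-[tert-butyl(diphenyl)silyl]oxypropan-2-yl}-7-iodo-6-methyl-1-[(2S)-2-methyloxiran-2-yl]hept-6-en-1-ol
Product: 17 (5S,6R,8R,11E)-8-{1-[tert-butyl(diphenyl)silyl]oxypropan-2-yl}-12-iodo-5,11-dimethyldodec-11-en-2-yne-5,6-diol (C15 epimers)
Conditions: CH3C≡CLi (excess), BF3·OEt2, THF, −78 °C
Reagents that add atoms: 1-propynyllithium, [Li]C#CC
Why: Lewis acid-promoted opening of an epoxide by an alkynyl borate (Yamaguchi–Hirao) at the unsubstituted carbon C5, which forms the C5–C6 bond and leaves the C4–O bond and therefore the C4 configuration untouched. The first equivalent converts the C3 hydroxyl into its alkoxide; an alkynyllithium does not exchange with the vinyl iodide.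

Step 12
Reactants: 17 (5S,6R,8R,11E)-8-{1-[tert-butyl(diphenyl)silyl]oxypropan-2-yl}-12-iodo-5,11-dimethyldodec-11-en-2-yne-5,6-diol
Product: 18 (5S,6R,8R,11E)-8-(1-hydroxypropan-2-yl)-12-iodo-5,11-dimethyldodec-11-en-2-yne-5,6-diol (C15 epimers)
Conditions: Bu4NF, THF, rt
Reagents that add atoms: none
Why: Fluoride cleavage of the silyl ether; vinyl iodide, alkyne and the diol should be inert.

Step 13
Reactants: 18 (5S,6R,8R,11E)-8-(1-hydroxypropan-2-yl)-12-iodo-5,11-dimethyldodec-11-en-2-yne-5,6-diol
Product: 21 (4R,6R)-6-[(2S)-2-hydroxyhex-4-yn-2-yl]-4-[(3E)-4-iodo-3-methylbut-3-en-1-yl]-3-methyloxan-2-one (C15 epimers), via hydroxy aldehyde 19 (not isolated), via lactol 20 (not isolated)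
Conditions: TEMPO (cat.), KBr (cat.), NaOCl, NaHCO3, CH2Cl2/H2O, 0 °C
Reagents that add atoms: none
Why: Nitroxyl-catalysed hypochlorite oxidation (Anelli conditions) is selective for the primary alcohol; the C16 aldehyde should close onto the C3 hydroxyl to the six-membered lactol, which is oxidised on to the lactone. Hypochlorite is preferred to a hypervalent iodine co-oxidant so that the C3/C4 glycol is not cleaved, and the tertiary C4 alcohol cannot be oxidised.

Step 14
Reactants: 21 (4R,6R)-6-[(2S)-2-hydroxyhex-4-yn-2-yl]-4-[(3E)-4-iodo-3-methylbut-3-en-1-yl]-3-methyloxan-2-one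
Product: 22 (4R,6R)-4-[(3E)-4-iodo-3-methylbut-3-en-1-yl]-3-methyl-6-[(2S)-2-(triethylsilyloxy)hex-4-yn-2-yl]oxan-2-one (C15 epimers)
Conditions: Et3SiOTf, 2,6-lutidine, CH2Cl2, −78→0 °C
Reagents that add atoms: triethylsilyl trifluoromethanesulfonate, CC[Si](CC)(CC)OS(=O)(=O)C(F)(F)F
Why: A silyl triflate with a hindered pyridine base silylates a tertiary alcohol; the protic group is masked so that it cannot interfere with the alkylidyne catalyst of step 19.

Step 15
Reactants: 22 (4R,6R)-4-[(3E)-4-iodo-3-methylbut-3-en-1-yl]-3-methyl-6-[(2S)-2-(triethylsilyloxy)hex-4-yn-2-yl]oxan-2-one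
Product: 23 (3S,4R,6R)-4-[(3E)-4-iodo-3-methylbut-3-en-1-yl]-3-methyl-6-[(2S)-2-(triethylsilyloxy)hex-4-yn-2-yl]oxan-2-one
Conditions: DBU, toluene, 80 °C; chromatography, minor epimer resubmitted
Reagents that add atoms: none
Why: Base-mediated epimerisation α to the lactone carbonyl through the enolate. C15 should settle in the configuration that places the C17 methyl equatorial and trans to the C14 chain, with the C1 and C3 substituents already equatorial, which is (15S); the vinyl iodide and the silyl ether should not be affected by an amidine base.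

Step 16
Reactants: 24 3-bromo-3-buten-1-ol; 25 propyne
Product: 26 3-methylidenehex-4-yn-1-ol
Conditions: PdCl2(PPh3)2 (cat.), CuI (cat.), Et3N, THF, rt
Reagents that add atoms: none
Why: Sonogashira coupling of a 2-bromo-1-alkene with a terminal alkyne forms the C7–C8 bond of the enyne; the free primary alcohol is tolerated.

Step 17
Reactants: 26 3-methylidenehex-4-yn-1-ol
Product: 27 6-iodo-4-methylidenehex-2-yne
Conditions: I2, PPh3, imidazole, CH2Cl2, 0 °C
Reagents that add atoms: iodine, II
Why: Appel-type iodination of a primary alcohol under neutral conditions, which should not touch the enyne.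

Step 18
Reactants: 23 (3S,4R,6R)-4-[(3E)-4-iodo-3-methylbut-3-en-1-yl]-3-methyl-6-[(2S)-2-(triethylsilyloxy)hex-4-yn-2-yl]oxan-2-one; 27 6-iodo-4-methylidenehex-2-yne
Product: 29 (3S,4R,6R)-3-methyl-4-[(3E)-3-methyl-7-methylidenedec-3-en-8-yn-1-yl]-6-[(2S)-2-(triethylsilyloxy)hex-4-yn-2-yl]oxan-2-one (seco diyne), via alkylzinc iodide 28 (not isolated)
Conditions: 27, Zn dust, LiCl, THF, 40 °C; then 23, Pd(dppf)Cl2 (cat.), THF, rt→50 °C
Reagents that add atoms: none
Why: Zinc insertion into the primary alkyl iodide followed by Negishi sp3–sp2 cross-coupling forms the C10–C11 bond with retention of the (E)-geometry. An alkylzinc halide should not attack the lactone, the silyl ether or the internal alkynes.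

Step 19
Reactants: 29 (3S,4R,6R)-3-methyl-4-[(3E)-3-methyl-7-methylidenedec-3-en-8-yn-1-yl]-6-[(2S)-2-(triethylsilyloxy)hex-4-yn-2-yl]oxan-2-one
Product: 30 (1R,3R,4S,11E,15S)-4-(triethylsilyloxy)cembra-8(19),11-dien-6-yn-16,3-olide (14-membered C6≡C7 cycloalkyne)
Conditions: Mo(≡CC6H4OMe-4)(OSiPh3)3 (cat.), 5 Å molecular sieves, toluene (high dilution), 80 °C
Reagents that add atoms: none
Why: Ring-closing alkyne metathesis: the molybdenum alkylidyne adds to one propynyl terminus to give a metallacyclobutadiene, cycloreversion expels 2-butyne and leaves a substrate-bound alkylidyne, and the same sequence with the second propynyl group forms the C6≡C7 bond. The closest known reaction type is the ring closure of methyl-capped diynes to cycloalkynes of fourteen and more members with molybdenum alkylidyne triarylsilanolate catalysts, including substrates in which one alkyne is the end of a 1,3-enyne. The 14-membered carbocycle is closed by end-to-end union of the two alkyne termini, with the new triple bond inside the ring and the existing lactone as the bridge from C1 to C3. No stereocentre is formed or touched and a triple bond has no geometry, so there is no stereochemical outcome to control. The step needs selectivity for alkynes over the C11=C12 and C8=C19 olefins, which an alkylidyne of this type provides because it does not engage olefins, and tolerance of the lactone and the silyl ether, which the silanolate ligand set provides; the C4 hydroxyl is silylated so that no protic group can protonate the alkylidyne or exchange the ligands. It needs ring closure to win over acyclic diyne metathesis, which high dilution and the sieves should secure, the sieves by adsorbing 2-butyne so that each productive step is irreversible. The lactone helps by fixing the C1–C2–C3 segment and so reducing the free rotors between the two termini, and fourteen members are enough to span the linear C5–C6≡C7–C8 unit.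

Step 20
Reactants: 30 (1R,3R,4S,11E,15S)-4-(triethylsilyloxy)cembra-8(19),11-dien-6-yn-16,3-olide
Product: 31 (1R,3R,4S,11E,15S)-4-hydroxycembra-8(19),11-dien-6-yn-16,3-olide
Conditions: HF·pyridine, pyridine, THF, 0 °C→rt
Reagents that add atoms: none
Why: Fluoride cleavage of a tertiary triethylsilyl ether; buffering with pyridine should protect the lactone and the enyne.

Step 21
Reactants: 31 (1R,3R,4S,11E,15S)-4-hydroxycembra-8(19),11-dien-6-yn-16,3-olide
Product: 33 (1R,3R,4S,11E,15S)-4-hydroxy-7-oxocembra-8(19),11-dien-16,3-olide, via dihydrofuran 32 (not isolated)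
Conditions: Ph3PAuNTf2 (cat.), CH2Cl2, rt; then PPTS, THF/H2O, rt
Reagents that add atoms: water, O
Why: Gold-catalysed 5-endo-dig hydroalkoxylation of a homopropargylic alcohol: the C4 hydroxyl can only add to C7, since addition to C6 would need a four-membered ring, and C7 is also the alkyne carbon whose positive charge the C8=C19 olefin stabilises. The cyclic dienol ether 32 is then hydrolysed by protonation at C6 and addition of water at C7; collapse of the hemiketal returns the C4 hydroxyl and leaves the C7 ketone conjugated with the C8 methylene.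

Step 22
Reactants: 33 (1R,3R,4S,11E,15S)-4-hydroxy-7-oxocembra-8(19),11-dien-16,3-olide
Product: 34 (1R,3R,4S,7S,11E,15S)-4,7-dihydroxycembra-8(19),11-dien-16,3-olide
Conditions: (R)-2-methyl-CBS-oxazaborolidine, catecholborane, toluene/CH2Cl2, −78 °C
Reagents that add atoms: none
Why: Corey–Bakshi–Shibata 1,2-reduction of an α-methylene ketone; the sp2 carbon C8 is the large group and the C6 methylene the small one, so the (R)-catalyst should give the (7S)-alcohol. The lactone and the isolated olefin should not react with catecholborane at this temperature.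

Step 23
Reactants: 34 (1R,3R,4S,7S,11E,15S)-4,7-dihydroxycembra-8(19),11-dien-16,3-olide
Product: 35 (1R,3R,4S,7S,11S,12S,15S)-11,12-epoxy-4,7-dihydroxycembr-8(19)-en-16,3-olide (target)
Conditions: L-fructose-derived Shi ketone (cat.), KHSO5, K2CO3, Bu4NHSO4, MeCN/CH2(OMe)2/aq. buffer (pH 10.5), 0 °C
Reagents that add atoms: potassium peroxymonosulfate, [K+].[O-]S(=O)(=O)OO
Why: Shi epoxidation by a chiral dioxirane; the electron-rich trisubstituted C11=C12 olefin should react faster than the 1,1-disubstituted allylic C8=C19 olefin. The ketone of the L series is the mirror image of the D-fructose-derived catalyst, which gives (R,R)-epoxides from (E)-trisubstituted olefins, and should therefore deliver oxygen to the face that gives the (11S,12S)-epoxide; the buffered medium should spare the epoxide and the lactone.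

## Compound list

1 | (R)-(+)-limonene | CC1=CC[C@@H](CC1)C(C)=C | starting material
2 | 9-{2-[(1R)-4-methylcyclohex-3-en-1-yl]propyl}-9-borabicyclo[3.3.1]nonane (C15 epimers) | CC1=CC[C@@H](CC1)C(C)CB1C2CCCC1CCC2 | intermediate
3 | 2-[(1R)-4-methylcyclohex-3-en-1-yl]propan-1-ol (C15 epimers) | CC1=CC[C@@H](CC1)C(C)CO | intermediate
4 | tert-butyl{2-[(1R)-4-methylcyclohex-3-en-1-yl]propoxy}diphenylsilane (C15 epimers) | CC1=CC[C@@H](CC1)C(C)CO[Si](c1ccccc1)(c1ccccc1)C(C)(C)C | intermediate
5 | (3R)-3-{1-[tert-butyl(diphenyl)silyl]oxypropan-2-yl}-6-hydroperoxy-6-methoxyheptanal | COC(C)(OO)CC[C@H](CC=O)C(C)CO[Si](c1ccccc1)(c1ccccc1)C(C)(C)C | intermediate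
6 | tert-butyl{2-[(3R)-6-hydroperoxy-1,1,6-trimethoxyheptan-3-yl]propoxy}diphenylsilane | COC(C)(OO)CC[C@H](CC(OC)OC)C(C)CO[Si](c1ccccc1)(c1ccccc1)C(C)(C)C | intermediate
7 | (5R)-7-{[tert-butyl(diphenyl)silyl]oxy}-5-(2,2-dimethoxyethyl)-6-methylheptan-2-one (C15 epimers) | CC(=O)CC[C@H](CC(OC)OC)C(C)CO[Si](c1ccccc1)(c1ccccc1)C(C)(C)C | intermediate
8 | diethyl (5R)-7-{[tert-butyl(diphenyl)silyl]oxy}-5-(2,2-dimethoxyethyl)-6-methylhept-1-en-2-yl phosphate | C=C(OP(=O)(OCC)OCC)CC[C@H](CC(OC)OC)C(C)CO[Si](c1ccccc1)(c1ccccc1)C(C)(C)C | intermediate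
9 | tert-butyl{[(3R)-3-(2,2-dimethoxyethyl)-2-methylhept-6-yn-1-yl]oxy}diphenylsilane (C15 epimers) | C#CCC[C@H](CC(OC)OC)C(C)CO[Si](c1ccccc1)(c1ccccc1)C(C)(C)C | intermediate
10 | (3R)-3-{1-[tert-butyl(diphenyl)silyl]oxypropan-2-yl}hept-6-ynal (C15 epimers) | C#CCC[C@H](CC=O)C(C)CO[Si](c1ccccc1)(c1ccccc1)C(C)(C)C | intermediate
11 | (5R)-5-{1-[tert-butyl(diphenyl)silyl]oxypropan-2-yl}-2-methylnon-1-en-8-yn-3-ol (C3 and C15 epimers) | C#CCC[C@H](CC(O)C(C)=C)C(C)CO[Si](c1ccccc1)(c1ccccc1)C(C)(C)C | intermediate
12 | (E)-alkenyl(dimethyl)alane of 11, hydroxyl as dimethylaluminium alkoxide | C[Al](C)/C=C(\C)CC[C@H](CC(O[Al](C)C)C(C)=C)C(C)CO[Si](c1ccccc1)(c1ccccc1)C(C)(C)C | intermediate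
13 | (5R,8E)-5-{1-[tert-butyl(diphenyl)silyl]oxypropan-2-yl}-9-iodo-2,8-dimethylnona-1,8-dien-3-ol (C3 and C15 epimers) | I/C=C(\C)CC[C@H](CC(O)C(C)=C)C(C)CO[Si](c1ccccc1)(c1ccccc1)C(C)(C)C | intermediate
14 | (5R,8E)-5-{1-[tert-butyl(diphenyl)silyl]oxypropan-2-yl}-9-iodo-2,8-dimethylnona-1,8-dien-3-one (C15 epimers) | I/C=C(\C)CC[C@H](CC(=O)C(C)=C)C(C)CO[Si](c1ccccc1)(c1ccccc1)C(C)(C)C | intermediate
15 | (3R,5R,8E)-5-{1-[tert-butyl(diphenyl)silyl]oxypropan-2-yl}-9-iodo-2,8-dimethylnona-1,8-dien-3-ol (C15 epimers) | I/C=C(\C)CC[C@H](C[C@@H](O)C(C)=C)C(C)CO[Si](c1ccccc1)(c1ccccc1)C(C)(C)C | intermediate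
16 | (1R,3R,6E)-3-{1-[tert-butyl(diphenyl)silyl]oxypropan-2-yl}-7-iodo-6-methyl-1-[(2S)-2-methyloxiran-2-yl]hept-6-en-1-ol (C15 epimers) | I/C=C(\C)CC[C@H](C[C@@H](O)[C@]1(C)CO1)C(C)CO[Si](c1ccccc1)(c1ccccc1)C(C)(C)C | intermediate
17 | (5S,6R,8R,11E)-8-{1-[tert-butyl(diphenyl)silyl]oxypropan-2-yl}-12-iodo-5,11-dimethyldodec-11-en-2-yne-5,6-diol (C15 epimers) | I/C=C(\C)CC[C@H](C[C@@H](O)[C@@](C)(O)CC#CC)C(C)CO[Si](c1ccccc1)(c1ccccc1)C(C)(C)C | intermediate
18 | (5S,6R,8R,11E)-8-(1-hydroxypropan-2-yl)-12-iodo-5,11-dimethyldodec-11-en-2-yne-5,6-diol (C15 epimers) | I/C=C(\C)CC[C@H](C[C@@H](O)[C@@](C)(O)CC#CC)C(C)CO | intermediate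
19 | 2-[(1E,5R,7R,8S)-7,8-dihydroxy-1-iodo-2,8-dimethyldodec-1-en-10-yn-5-yl]propanal | I/C=C(\C)CC[C@H](C[C@@H](O)[C@@](C)(O)CC#CC)C(C)C=O | intermediate
20 | (4R,6R)-6-[(2S)-2-hydroxyhex-4-yn-2-yl]-4-[(3E)-4-iodo-3-methylbut-3-en-1-yl]-3-methyloxan-2-ol | I/C=C(\C)CC[C@@H]1C[C@@H](OC(O)C1C)[C@@](C)(O)CC#CC | intermediate
21 | (4R,6R)-6-[(2S)-2-hydroxyhex-4-yn-2-yl]-4-[(3E)-4-iodo-3-methylbut-3-en-1-yl]-3-methyloxan-2-one (C15 epimers) | I/C=C(\C)CC[C@@H]1C[C@@H](OC(=O)C1C)[C@@](C)(O)CC#CC | intermediate
22 | (4R,6R)-4-[(3E)-4-iodo-3-methylbut-3-en-1-yl]-3-methyl-6-[(2S)-2-(triethylsilyloxy)hex-4-yn-2-yl]oxan-2-one (C15 epimers) | I/C=C(\C)CC[C@@H]1C[C@@H](OC(=O)C1C)[C@@](C)(O[Si](CC)(CC)CC)CC#CC | intermediate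
23 | (3S,4R,6R)-4-[(3E)-4-iodo-3-methylbut-3-en-1-yl]-3-methyl-6-[(2S)-2-(triethylsilyloxy)hex-4-yn-2-yl]oxan-2-one | I/C=C(\C)CC[C@@H]1C[C@@H](OC(=O)[C@H]1C)[C@@](C)(O[Si](CC)(CC)CC)CC#CC | intermediate
24 | 3-bromo-3-buten-1-ol | OCCC(Br)=C | starting material
25 | propyne | CC#C | starting material
26 | 3-methylidenehex-4-yn-1-ol | CC#CC(=C)CCO | intermediate
27 | 6-iodo-4-methylidenehex-2-yne | CC#CC(=C)CCI | intermediate
28 | (3-methylidenehex-4-yn-1-yl)zinc iodide | CC#CC(=C)CC[Zn]I | intermediate
29 | (3S,4R,6R)-3-methyl-4-[(3E)-3-methyl-7-methylidenedec-3-en-8-yn-1-yl]-6-[(2S)-2-(triethylsilyloxy)hex-4-yn-2-yl]oxan-2-one | CC#CC(=C)CC/C=C(\C)CC[C@@H]1C[C@@H](OC(=O)[C@H]1C)[C@@](C)(O[Si](CC)(CC)CC)CC#CC | intermediate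
30 | (1R,3R,4S,11E,15S)-4-(triethylsilyloxy)cembra-8(19),11-dien-6-yn-16,3-olide | C=C1CC/C=C(\C)CC[C@@H]2C[C@@H](OC(=O)[C@H]2C)[C@@](C)(O[Si](CC)(CC)CC)CC#C1 | intermediate
31 | (1R,3R,4S,11E,15S)-4-hydroxycembra-8(19),11-dien-6-yn-16,3-olide | C=C1CC/C=C(\C)CC[C@@H]2C[C@@H](OC(=O)[C@H]2C)[C@@](C)(O)CC#C1 | intermediate
32 | (1R,3R,4S,11E,15S)-4,7-epoxycembra-6,8(19),11-trien-16,3-olide (2-alkenyl-4,5-dihydrofuran) | C=C1CC/C=C(\C)CC[C@@H]2C[C@@H](OC(=O)[C@H]2C)[C@]3(C)CC=C1O3 | intermediate
33 | (1R,3R,4S,11E,15S)-4-hydroxy-7-oxocembra-8(19),11-dien-16,3-olide | C=C1CC/C=C(\C)CC[C@@H]2C[C@@H](OC(=O)[C@H]2C)[C@@](C)(O)CCC1=O | intermediate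
34 | (1R,3R,4S,7S,11E,15S)-4,7-dihydroxycembra-8(19),11-dien-16,3-olide | C=C1CC/C=C(\C)CC[C@@H]2C[C@@H](OC(=O)[C@H]2C)[C@@](C)(O)CC[C@@H]1O | intermediate
35 | (1R,3R,4S,7S,11S,12S,15S)-11,12-epoxy-4,7-dihydroxycembr-8(19)-en-16,3-olide | C=C1CC[C@@H]2O[C@@]2(C)CC[C@@H]2C[C@@H](OC(=O)[C@H]2C)[C@@](C)(O)CC[C@@H]1O | target

## Step count and the least certain steps

Total: 23 steps. Longest linear sequence: 21 steps (steps 1–15 and 18–23, from 1 to 35); the side branch to 27 is 2 steps (16 and 17).

Step 19 (key step). The most likely failure is that intermolecular metathesis to linear and cyclic oligomers outruns ring closure, because the two arms leave the lactone in diverging equatorial directions, or that turnover stalls at the conjugated enyne terminus. Fallback: close the same ring at C7–C8 by an intramolecular Sonogashira coupling, which reaches the same cycloalkyne. It sets out from epoxy alcohol 16. Opening with Me3SiC≡CLi and BF3·OEt2 should give the silylalkyne diol F1, and Bu4NF removes both silyl groups to give the terminal alkyne triol F2. The oxidation of step 13 then gives the hydroxy lactone F3, silylation as in step 14 the triethylsilyl ether F4, and equilibration as in step 15 the (15S)-lactone F5. In parallel, 24 is converted with I2, PPh3 and imidazole into 2-bromo-4-iodobut-1-ene F6, zinc insertion gives (3-bromobut-3-en-1-yl)zinc iodide F7, and Negishi coupling with F5, in which the vinyl iodide should react and the vinyl bromide not, gives the bromo alkyne F8. Slow addition of F8 to Pd(PPh3)4, CuI and i-Pr2NH at high dilution should form the C7–C8 bond, and the route is rejoined at 30.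

Step 21. The most likely failure is that the gold-activated alkyne is captured by the C11=C12 olefin across the ring (a 1,6-enyne carbocyclisation) faster than by the hydroxyl, or that the hydrolysis stops at the bridged hemiketal. Fallback: deliver the oxygen through a silicon tether. From 31, silylation with 1,1,3,3-tetramethyldisilazane should give the dimethylsilyl ether F9; Cp*Ru(MeCN)3PF6 should then add Si–H across the alkyne in the endo, trans sense to the six-membered cyclic siloxane F10 with silicon on C7; Tamao–Fleming oxidation (KF, KHCO3, H2O2) converts the C7–Si bond into the ketone and frees the C4 hydroxyl, returning to 33.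

Step 22. The most likely failure is poor facial selectivity, because the conformation of the macrocycle, or partial hemiketal formation with the C4 hydroxyl, overrides the preference of the oxazaborolidine. Fallback: use the ring's own preference and correct it if needed. From 33, reduction with NaBH4 and CeCl3·7H2O would be tried; should it favour the (7R)-alcohol F11, Mitsunobu esterification with 4-nitrobenzoic acid, PPh3 and DIAD would invert C7 to the (7S)-4-nitrobenzoate F12, and brief methanolysis (K2CO3, MeOH, 0 °C) returns to 34.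

Step 23. The most likely failure is that the macrocycle exposes mainly one face of C11=C12 and this face opposes the one the dioxirane prefers, so that the wrong epoxide or a mixture forms; slow lactone hydrolysis at the buffered pH is a lesser concern. Fallback: if the ring directs electrophiles to the wrong face, use that preference through a bromohydrin, which places the oxygen on the opposite face. From 34, N-bromosuccinimide in aqueous THF should form the bromonium ion on the accessible face and water should open it at the tertiary C12 from behind, giving the (11R,12S)-bromohydrin F13; K2CO3 in MeOH then closes the epoxide with inversion at C11 and gives 35.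

Step 15. The most likely failure is an insufficient thermodynamic bias, so that equilibration leaves a large share of the (15R)-lactone and repeated recycling erodes material. Fallback: settle C15 at the start by separation. From 3, acylation with 3,5-dinitrobenzoyl chloride and fractional crystallisation of the diastereomeric esters should give the (2S)-3,5-dinitrobenzoate F14; K2CO3 in MeOH gives the single (2S)-alcohol F15, which enters step 2 in place of 3. All compounds from 4 to 22 are then single C15 epimers, and the material reached after step 14 is 23 itself, so step 15 is no longer needed.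

## Further compounds

F1 | step 19 | (4S,5R,7R,10E)-7-{1-[tert-butyl(diphenyl)silyl]oxypropan-2-yl}-11-iodo-4,10-dimethyl-1-(trimethylsilyl)undec-10-en-1-yne-4,5-diol (C15 epimers) | I/C=C(\C)CC[C@H](C[C@@H](O)[C@@](C)(O)CC#C[Si](C)(C)C)C(C)CO[Si](c1ccccc1)(c1ccccc1)C(C)(C)C
F2 | step 19 | (4S,5R,7R,10E)-7-(1-hydroxypropan-2-yl)-11-iodo-4,10-dimethylundec-10-en-1-yne-4,5-diol (C15 epimers) | I/C=C(\C)CC[C@H](C[C@@H](O)[C@@](C)(O)CC#C)C(C)CO
F3 | step 19 | (4R,6R)-6-[(2S)-2-hydroxypent-4-yn-2-yl]-4-[(3E)-4-iodo-3-methylbut-3-en-1-yl]-3-methyloxan-2-one (C15 epimers) | I/C=C(\C)CC[C@@H]1C[C@@H](OC(=O)C1C)[C@@](C)(O)CC#C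
F4 | step 19 | (4R,6R)-4-[(3E)-4-iodo-3-methylbut-3-en-1-yl]-3-methyl-6-[(2S)-2-(triethylsilyloxy)pent-4-yn-2-yl]oxan-2-one (C15 epimers) | I/C=C(\C)CC[C@@H]1C[C@@H](OC(=O)C1C)[C@@](C)(O[Si](CC)(CC)CC)CC#C
F5 | step 19 | (3S,4R,6R)-4-[(3E)-4-iodo-3-methylbut-3-en-1-yl]-3-methyl-6-[(2S)-2-(triethylsilyloxy)pent-4-yn-2-yl]oxan-2-one | I/C=C(\C)CC[C@@H]1C[C@@H](OC(=O)[C@H]1C)[C@@](C)(O[Si](CC)(CC)CC)CC#C
F6 | step 19 | 2-bromo-4-iodobut-1-ene | C=C(Br)CCI
F7 | step 19 | (3-bromobut-3-en-1-yl)zinc iodide | C=C(Br)CC[Zn]I
F8 | step 19 | (3S,4R,6R)-4-[(3E)-7-bromo-3-methylocta-3,7-dien-1-yl]-3-methyl-6-[(2S)-2-(triethylsilyloxy)pent-4-yn-2-yl]oxan-2-one | C=C(Br)CC/C=C(\C)CC[C@@H]1C[C@@H](OC(=O)[C@H]1C)[C@@](C)(O[Si](CC)(CC)CC)CC#C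
F9 | step 21 | (1R,3R,4S,11E,15S)-4-(dimethylsilyloxy)cembra-8(19),11-dien-6-yn-16,3-olide | C=C1CC/C=C(\C)CC[C@@H]2C[C@@H](OC(=O)[C@H]2C)[C@@](C)(O[SiH](C)C)CC#C1
F10 | step 21 | cyclic siloxane of 31 with O–SiMe2 bridging C4 and C7 and a C6=C7 double bond (six-membered 1,2-oxasiline) | C=C1CC/C=C(\C)CC[C@@H]2C[C@@H](OC(=O)[C@H]2C)[C@]3(C)CC=C1[Si](C)(C)O3
F11 | step 22 | (1R,3R,4S,7R,11E,15S)-4,7-dihydroxycembra-8(19),11-dien-16,3-olide | C=C1CC/C=C(\C)CC[C@@H]2C[C@@H](OC(=O)[C@H]2C)[C@@](C)(O)CC[C@H]1O
F12 | step 22 | (7S)-7-O-(4-nitrobenzoyl) derivative of 34 | C=C1CC/C=C(\C)CC[C@@H]2C[C@@H](OC(=O)[C@H]2C)[C@@](C)(O)CC[C@@H]1OC(=O)c1ccc(cc1)[N+](=O)[O-]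
F13 | step 23 | (1R,3R,4S,7S,11R,12S,15S)-11-bromo-4,7,12-trihydroxycembr-8(19)-en-16,3-olide | C=C1CC[C@@H](Br)[C@@](C)(O)CC[C@@H]2C[C@@H](OC(=O)[C@H]2C)[C@@](C)(O)CC[C@@H]1O
F14 | step 15 | (2S)-2-[(1R)-4-methylcyclohex-3-en-1-yl]propyl 3,5-dinitrobenzoate | CC1=CC[C@@H](CC1)[C@H](C)COC(=O)c1cc(cc(c1)[N+](=O)[O-])[N+](=O)[O-]
F15 | step 15 | (2S)-2-[(1R)-4-methylcyclohex-3-en-1-yl]propan-1-ol | CC1=CC[C@@H](CC1)[C@H](C)CO
A1 | alternative 1 | 7-O-triethylsilyl ether of the target | C=C1CC[C@@H]2O[C@@]2(C)CC[C@@H]2C[C@@H](OC(=O)[C@H]2C)[C@@](C)(O)CC[C@@H]1O[Si](CC)(CC)CC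
A2 | alternative 1 | (2S)-2-[(1R,3S,4S,7S,11S,12S)-3,4:11,12-diepoxy-7-(triethylsilyloxy)cembr-8(19)-en-1-yl]propanoic acid (bis-epoxy acid) | C=C1CC[C@@H]2O[C@@]2(C)CC[C@@H]([C@H](C)C(O)=O)C[C@@H]2O[C@@]2(C)CC[C@@H]1O[Si](CC)(CC)CC
A3 | alternative 2 | (E)-olefin macrocycle, lactol methyl acetal, 7-O-tert-butyldimethylsilyl ether | C=C1CC/C=C(\C)CC[C@@H]2C[C@@H](OC(OC)[C@H]2C)[C@@](C)(O)CC[C@@H]1O[Si](C)(C)C(C)(C)C
A4 | alternative 2 | seco keto aldehyde with C11 aldehyde and C12 methyl ketone, lactol methyl acetal | O=CCCC(=C)[C@@H](O[Si](C)(C)C(C)(C)C)CC[C@](C)(O)[C@H]1C[C@@H](CCC(C)=O)[C@H](C)C(OC)O1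
A5 | alternative 3 | macrocyclic C1 dithiane with free C3 hydroxyl | C=C1CC/C=C(\C)CCC2(SCCCS2)C[C@@H](O)[C@@](C)(O[Si](CC)(CC)CC)CC[C@@H]1O[Si](C)(C)C(C)(C)C
A6 | alternative 3 | acyclic C14 iodide with C2–C3 epoxide | ICC/C(C)=C/CCC(=C)[C@@H](O[Si](C)(C)C(C)(C)C)CC[C@](C)(O[Si](CC)(CC)CC)[C@H]1CO1
A7 | alternative 3 | 1,3-dithiane | C1CSCSC1
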